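A flask that still held 63.5 % of its substrate at 300 min, with partner charged at 1.30 equiv, cannot have stopped for want of reagent. You asked for a quick number on the violet flask, with the hunch that more partner would push it on, so here is what I had.

- violet: substrate 0.13 M; partner 1.3 equiv; free catalyst 2 mol%; temperature 80 °C; the very flask that is asked about, followed so far
- flask: substrate 0.13 M; partner 1.30 equiv; free catalyst 2 mol%; temperature 80 °C; time 5.0 h

- violet (time / min: target / %, substrate / %): 25.0: 21.4, 70.2; 50.0: 25.2, 64.9; 80.0: 25.4, 65.3; 150: 26.0, 63.8; 300: 25.7, 63.5

(standard deviation of a reading: 0.5 percentage points)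

- Thursday's: change nothing and wait 10 h more
- Monday's: at 5.0 h take out 90 % of the target then present, then wait 10 h
- Sunday's: at 5.0 h add free catalyst, 50.0 % of the amount charged, then wait 10 h
- Friday's: at 5.0 h add partner, 50.0 % of the amount charged, then wait 10 h
- Saturday's: at 5.0 h raise the temperature by 10 K, then wait 10 h

- target taken out counts as made
- the earlier runs do not show what temperature does; that part of a forecast is a guess
- additions bring no volume worth counting

1. target, in percent of the substrate first charged, at 5.0 h
2. which option adds most target ("none" when 2 percentage points or less is all one gets) (Thursday's / Monday's / Sunday's / Friday's / Saturday's / none)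
3. target present, with what was taken out counted in, in percent of the substrate first charged, after Thursday's
4. target present, with what was taken out counted in, in percent of the substrate first charged, after Friday's

I counted turnovers. Target read 25.2 % at 50.0 min and 25.7 % at 300 min, a change within the scatter of 0.5 percentage points, so I took the flat stretch as the end of the catalyst's working life, though that was a reading and no proof. The charge of catalyst stood at 12.8 turnovers counted in target, and this turnover number, target standing per catalyst charged as fractions of the charge, was what I carried. If a catalyst lives a fixed span, its turnovers go with the substrate it meets. Sunday's catalyst, 1.00 % of the substrate charge, would meet 63.5 % of the substrate, so I expected it to add 8.2 points. I put now at the plateau of 25.7 % and left Thursday's and Friday's there too, since neither brings catalyst.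

The forecast gave 25.7 % for now, within 25.2 % to 26.2 %, then 25.8 % after Thursday's and 26 % after Friday's, the latter with a range up to 34 %. It chose Sunday's, on the grounds “I read this as the catalyst dying”. It expected 9 to 12 points from fresh catalyst, where I had 8.2 points.

The flask gave 26.1 % at 5.0 h, 26.1 % after Thursday's and 26.1 % after Friday's, and Sunday's was best, adding 7.5 points to end at 33.5 %. The forecast's now would have left its range in a flask charged at 2.6 mol%, where the answer has moved by 5 points.

    2 free catalyst ⇌ resting dimer (K = 540 M⁻¹, k = 39.0 M⁻¹ s⁻¹, Ea = 43.0 kJ mol⁻¹, ΔH = −50.0 kJ mol⁻¹)
    partner + catalyst intermediate → free catalyst + target (k = 1.90 M⁻¹ s⁻¹, Ea = 59.0 kJ mol⁻¹)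
    free catalyst → spent catalyst (k = 0.00180 s⁻¹, Ea = 105 kJ mol⁻¹)
    free catalyst + open intermediate ⇌ catalyst intermediate (K = 170 M⁻¹, k = 3.90 M⁻¹ s⁻¹, Ea = 50.0 kJ mol⁻¹, ΔH = 4.00 kJ mol⁻¹)
    free catalyst + target → free catalyst + over-reaction product (k = 0.220 M⁻¹ s⁻¹, Ea = 48.0 kJ mol⁻¹)
    substrate + free catalyst ⇌ free catalyst + open intermediate (K = 0.130, k = 0.720 M⁻¹ s⁻¹, Ea = 53.0 kJ mol⁻¹, ΔH = −38.0 kJ mol⁻¹)
    (constants at 80 °C)

The neighbouring flask took 0.33 M of substrate against 0.13 M, on the same recipe otherwise. Turnovers going with substrate gave 32.6, so 65.2 % of the charge should have passed through target. At 300 min that flask held 40.8 % target and 22.0 % over-reaction product, together 62.8 %.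

(The data come from a simulation with constants of no real substance; the scatter is artificial.)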